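**Free partner.** Count the coupling partner that is free, not the partner that was dosed: in my reckoning for this flask I treated the substrate as shared between two products, the isomer of the product and the side product, and set the target aside.

all flasks: substrate 1.5 M
- elm: coupling partner 0.90 M (fed, over 25 h); the very flask that is asked about, followed so far; the fed solution adds 0.10 times the starting volume
- flask: coupling partner 0.900 M (fed, over 25 h); the fed solution adds 0.10 times the starting volume; time 25 h

elm run (percent of the substrate charged)

| time / h | tautomer / % | isomer of the product / % | substrate / % | side product / % | target / % |
|---|---|---|---|---|---|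
| 1.33 | 3.5 | 1.1 | 73.4 | 19.9 | 0.8 |
| 3.00 | 3.5 | 3.2 | 49.8 | 40.0 | 0.5 |
| 4.00 | 2.4 | 4.7 | 39.7 | 47.6 | 0 |
| 6.00 | 0 | 5.6 | 21.7 | 60.8 | 1.5 |
| 8.00 | 0 | 8.6 | 13.0 | 68.1 | 1.6 |
| 10.0 | 0 | 9.0 | 7.3 | 71.5 | 2.8 |

(each reading ± 1 percentage point)

1. the species that holds most of what was charged as substrate, at 25 h (isomer of the product / side product / tautomer / substrate / target)
2. the largest share itself, whichever of these holds it, in percent of the substrate charged

- charges are per starting volume, the dose included; the dosed solution carries all of it
- the numbers in the tables scatter by 1 percentage point (one standard deviation)
- a reading or a percentage of target counts all its forms, free or not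
- a reading or a percentage of substrate is of its free form alone

**Partner dose.** Between 6.00 h and 10.0 h the readings of the elm run gained 0.318 of isomer of the product per side product. My first round divided that by the dose at 8.00 h, 0.288 M, and gave 1.10 L mol⁻¹. But I took isomer of the product and target to hold one partner each, so I put that back, which left c(coupling partner) at 0.135 M. The second round gave a reading of 2.35 L mol⁻¹, the selectivity factor: isomer of the product formed per side product formed, per mole per litre of free partner. By hand, a faster dose raises c(coupling partner) and so the isomer of the product gained per side product.

**Substrate charge.** By hand, more substrate at the same dose takes up partner faster and lowers that gain. The readings of the elm run gave the substrate a mean life of 3.67 h, so I added that much dosing to my free partner at 10.0 h and reckoned 0.315 M. That made 0.742 of isomer of the product per side product, and sharing the substrate read at 10.0 h in that ratio gave me 75.7% of side product.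

**The forecast.** The forecast named side product at 60%, within 46% to 71%, lower than my figure, saying “Both of these drain the side product modestly”.

**The result.** The flask gave side product at 75.6%, with 12.5% of isomer of the product.

    substrate + target ⇌ idle adduct, settled at all times (K = 0.230 L mol⁻¹)
    tautomer → decomposed reagent (k = 0.452 h⁻¹)
    substrate ⇌ tautomer (K = 0.198, k = 0.312 h⁻¹)
    tautomer → side product (k = 3.24 h⁻¹)
    coupling partner + tautomer → target (k = 0.743 L mol⁻¹ h⁻¹)
    substrate + coupling partner → isomer of the product (k = 0.432 L mol⁻¹ h⁻¹)

**Neighbour flask.** This flask's end ratio of 0.165 corresponds, through the selectivity factor, to a mean free partner of 0.0700 M. Scaling that by the charge for the neighbour flask with 2.2 M of coupling partner gave 0.171 M and a ratio of 0.403. Keeping the sum of the two products, I reckoned 62.8% of side product for that neighbour flask, and it held 65.4%.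

Readings and results were computed with constants of no real substance, and the scatter is random.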